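**Retrosynthetic overview** (disconnections listed from the first bond made to the last)
1. Side-chain C–C bond: aryl methyl ketone 1 and homoprenyl bromide 2, joined through Grignard reagent 3, give the racemic tertiary benzylic carbinol 4.
2. Benzylic C–H bond (the stereocentre): 4 is ionised to ortho-quinone methide 5, which a chiral Brønsted acid and a Hantzsch ester reduce enantioselectively to (S)-curcuphenol 6 (metal-free, stereoablative).
3. Biaryl C4–C4' bond: para–para oxidative homocoupling of two molecules of 6 gives the target 7, with both (S) centres already in place.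
4. Rings: none is built; both benzene rings arrive intact in 1.

The hand of the acid catalyst that furnishes the (S) product, as established by the first run, is the one used in Step 2.

Step 1
Reactants: 1 2'-hydroxy-4'-methylacetophenone [1-(2-hydroxy-4-methylphenyl)ethan-1-one]; 2 5-bromo-2-methylpent-2-ene (homoprenyl bromide)
Product: 4 racemic 2-(2-hydroxy-6-methylhept-5-en-2-yl)-5-methylphenol, via Grignard reagent 3 (not isolated)
Conditions: Mg turnings (2.6 equiv), THF, rt, 2 (2.5 equiv); then 1 (1.0 equiv), 0 °C → rt; H2O quench at 0 °C; crude 4 used after filtration through Et3N-washed silica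
Reagents that add atoms: none
Why: Grignard formation followed by 1,2-addition to the aryl ketone, in which one equivalent of 3 deprotonates the phenol and the chelated magnesium phenoxide takes the second at the carbonyl; the new carbinol centre is deliberately racemic because Step 2 erases it.

Step 2
Reactants: 4 racemic 2-(2-hydroxy-6-methylhept-5-en-2-yl)-5-methylphenol
Product: 6 (S)-curcuphenol = 5-methyl-2-[(2S)-6-methylhept-5-en-2-yl]phenol, via ortho-quinone methide 5 (not isolated)
Conditions: imidodiphosphoric acid built from two like-handed 3,3'-bis(2,4,6-triethylphenyl)-1,1'-bi-2-naphthol units (5 mol %; the enantiomer of the acid that gives 6), Hantzsch ester (diethyl 2,6-dimethyl-1,4-dihydropyridine-3,5-dicarboxylate, 1.4 equiv), 5 Å MS, PhMe, 25 °C, 4 added by syringe pump over 8 h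
Reagents that add atoms: none
Why: Proposed new method: the acid dehydrates 4 to ortho-quinone methide 5, whose E and Z forms interconvert through the catalyst-bound benzylic cation and its alkene tautomers (Curtin–Hammett), and the confined bifunctional acid holds the quinone methide oxygen (P–OH) and the Hantzsch N–H (P=O), seats the small methyl inside the pocket syn to the carbonyl with the homoprenyl chain pointing out (E form), and passes hydride to the open Re face of the exocyclic carbon to set (S), while slow addition keeps 5 too dilute to dimerise; the closest known reaction type is chiral phosphoric acid-catalysed transfer hydrogenation of 1,1-diaryl ortho-quinone methides with Hantzsch esters, which has not been shown for a methyl/primary-alkyl pair.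

Step 3
Reactants: 6 (S)-curcuphenol (two molecules)
Product: 7 target 2,2'-dimethyl-5,5'-bis[(2S)-6-methylhept-5-en-2-yl]-[1,1'-biphenyl]-4,4'-diol
Conditions: Cr(salen)Cl (10 mol %; salen = N,N'-bis(3,5-di-tert-butylsalicylidene)-1,2-cyclohexanediamine dianion; trivalent chromium), O2 (1 atm), ClCH2CH2Cl, 80 °C
Reagents that add atoms: none
Why: Aerobic oxidative phenol homocoupling, in which the chromium-bound phenoxyl species couples at the open position of highest spin density, C4 para to OH, as thymol-type 2,5-dialkylphenols do; the twisted 2,2'-dimethylbiphenol resists over-oxidation to a diphenoquinone, and neither stereocentre is touched, so two (S) units give the (S,S) dimer.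

**Compound list**
1 | 2'-hydroxy-4'-methylacetophenone | CC(=O)c1ccc(C)cc1O | starting material
2 | 5-bromo-2-methylpent-2-ene | CC(C)=CCCBr | starting material
3 | (4-methylpent-3-en-1-yl)magnesium bromide | CC(C)=CCC[Mg]Br | intermediate
4 | racemic 2-(2-hydroxy-6-methylhept-5-en-2-yl)-5-methylphenol | CC(C)=CCCC(C)(O)c1ccc(C)cc1O | intermediate
5 | 3-methyl-6-(6-methylhept-5-en-2-ylidene)cyclohexa-2,4-dien-1-one (E/Z mixture) | CC(C)=CCCC(C)=C1C=CC(C)=CC1=O | intermediate
6 | (S)-curcuphenol, 5-methyl-2-[(2S)-6-methylhept-5-en-2-yl]phenol | CC(C)=CCC[C@H](C)c1ccc(C)cc1O | intermediate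
7 | 2,2'-dimethyl-5,5'-bis[(2S)-6-methylhept-5-en-2-yl]-[1,1'-biphenyl]-4,4'-diol | CC(C)=CCC[C@H](C)c1cc(-c2cc([C@@H](C)CCC=C(C)C)c(O)cc2C)c(C)cc1O | target

**Totals**
Total steps: 3. Longest linear sequence: 3 (1 or 2 → 4 → 6 → 7).

Stereochemical bookkeeping: both centres are set in Step 2 and carried unchanged through Step 3. The 2,2'-dimethylbiaryl axis is not configurationally stable, so it adds no stereoelement. If 6 is obtained at 96:4 er, homocoupling gives about 92.2 % (S,S), 7.7 % meso and 0.2 % (R,R). The meso diastereomer is removed by preparative HPLC, or the er of 6 is raised first.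

**Steps most likely to fail** (ranked by risk: Step 2 > Step 3 > Step 1; taken in step order)

Step 1. Risk: Grignard reagent 3 forms poorly (Wurtz coupling), or ketone 1 is enolised instead of attacked. The fallback sets out from 1 and comes back at 4.
- 1 is deprotonated twice with commercial LDA (2.2 equiv, THF, −78 → 0 °C) to dilithium 1-(4-methyl-2-oxidophenyl)ethen-1-olate F1.
- F1 is C-alkylated with prenyl bromide (1-bromo-3-methylbut-2-ene, 1.0 equiv; 1 M HCl work-up) to 1-(2-hydroxy-4-methylphenyl)-5-methylhex-4-en-1-one F2.
- Commercial MeMgBr (2.5 equiv, THF, 0 °C; H2O quench) adds to F2 and gives 4.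
- The change: the side-chain C–C bond now comes from enolate alkylation, and the carbonyl addition uses the small methyl Grignard.

Step 2 (the new reaction). Risks: low er for the methyl/alkyl pair; hetero-Diels–Alder dimerisation of 5 with its styrene tautomers; slow ionisation of 4. The fallback uses known chemistry, sets out from 1 and comes back at 6.
- Ketone 1-(2-hydroxy-4-methylphenyl)-5-methylhex-4-en-1-one F2 is made from 1 through F1 as above.
- F2 is silylated (TBSCl, imidazole, DMF, 40 °C) to 1-{2-[(tert-butyldimethylsilyl)oxy]-4-methylphenyl}-5-methylhex-4-en-1-one F3.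
- F3 is methylenated by a Wittig reaction (Ph3PCH3Br, KOtBu, THF, 0 °C → rt) to tert-butyldimethyl[5-methyl-2-(6-methylhepta-1,5-dien-2-yl)phenoxy]silane F4.
- The terminal 1,1-disubstituted aryl alkene of F4 is hydrogenated with a chiral iridium P,N catalyst to tert-butyldimethyl{5-methyl-2-[(2S)-6-methylhept-5-en-2-yl]phenoxy}silane F5. Conditions: [Ir(cod)(ThrePHOX)]BArF (1 mol %; cod = 1,5-cyclooctadiene, ThrePHOX = threonine-derived phosphinite–oxazoline, BArF = tetrakis[3,5-bis(trifluoromethyl)phenyl]borate), H2 (1 bar), CH2Cl2, 0 °C, stopped after one equivalent of H2, ligand hand chosen for (S).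
- Bu4NF (THF, 0 °C, H2O work-up) then frees 6.
- Asymmetric hydrogenation of 2-aryl-1-alkenes with such catalysts is an established reaction class. The trisubstituted dialkyl alkene reacts far more slowly at 1 bar. The silyl ether blocks acid-triggered quinone methide chemistry during hydrogenation.

Step 3. Risks: ortho–para or C–O coupled isomers; oxidation of 6 to a quinone methide at the benzylic C–H; oxidation of the trisubstituted alkene. The fallback sets out from 6 and comes back at 7.
- Para-iodination with I2/morpholine (CH2Cl2, 0 °C → rt) gives 4-iodo-5-methyl-2-[(2S)-6-methylhept-5-en-2-yl]phenol F6.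
- One-pot Miyaura borylation/Suzuki homocoupling (B2pin2 0.5 equiv, Pd(dppf)Cl2 5 mol %, K2CO3, dioxane/H2O, 90 °C) runs through 5-methyl-2-[(2S)-6-methylhept-5-en-2-yl]-4-(4,4,5,5-tetramethyl-1,3,2-dioxaborolan-2-yl)phenol F7 and gives 7.
- The biaryl bond is fixed at C4 by the halogen, not by radical spin density.

**Further compounds**
F1 | step 1 | dilithium 1-(4-methyl-2-oxidophenyl)ethen-1-olate | [Li+].[Li+].C=C([O-])c1ccc(C)cc1[O-]
F2 | step 1 | 1-(2-hydroxy-4-methylphenyl)-5-methylhex-4-en-1-one | CC(C)=CCCC(=O)c1ccc(C)cc1O
F3 | step 2 | 1-{2-[(tert-butyldimethylsilyl)oxy]-4-methylphenyl}-5-methylhex-4-en-1-one | CC(C)=CCCC(=O)c1ccc(C)cc1O[Si](C)(C)C(C)(C)C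
F4 | step 2 | tert-butyldimethyl[5-methyl-2-(6-methylhepta-1,5-dien-2-yl)phenoxy]silane | C=C(CCC=C(C)C)c1ccc(C)cc1O[Si](C)(C)C(C)(C)C
F5 | step 2 | tert-butyldimethyl{5-methyl-2-[(2S)-6-methylhept-5-en-2-yl]phenoxy}silane | CC(C)=CCC[C@H](C)c1ccc(C)cc1O[Si](C)(C)C(C)(C)C
F6 | step 3 | 4-iodo-5-methyl-2-[(2S)-6-methylhept-5-en-2-yl]phenol | CC(C)=CCC[C@H](C)c1cc(I)c(C)cc1O
F7 | step 3 | 5-methyl-2-[(2S)-6-methylhept-5-en-2-yl]-4-(4,4,5,5-tetramethyl-1,3,2-dioxaborolan-2-yl)phenol | CC(C)=CCC[C@H](C)c1cc(B2OC(C)(C)C(C)(C)O2)c(C)cc1O
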